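## Retrosynthetic overview

1. Last bond: acylation of the free C8 hydroxyl of the furanone lactone core with (E)-2-(acetoxymethyl)but-2-enoic acid.
2. Ring 3 (3(2H)-furanone, formed last): the C1 carbinol of a macrocyclic 10-hydroxy-2-yne is oxidised and O10 adds to C3. The C2≡C3 triple bond stands for the dehydrated 1,3-dione of the biogenetic 10-hydroxy-1,3-dione → 3,10-hemiketal → furanone sequence.
3. Rings 1 and 2 (ten-membered carbocycle, then γ-lactone in the same flask): the C6–C7 bond, which is the farnesyl C1–C10 bond of germacrene biogenesis, is closed on an open chain from a (Z)-enal and a C7=C11–C13 allyl chloride with CrCl2. The C6 alkoxide then lactonises onto C12.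
4. Open chain: C1–C2 by acetylide addition of (Z)-3-methylpent-2-en-4-yn-1-ol; C7 and C11–C13 by Morita–Baylis–Hillman then Corey–Kim chlorination; C8–O by enamine α-oxyamination; C10 with its oxygen and methyl from (R)-linalool by double ozonolysis.
5. Ring order: carbocycle → lactone → furanone. C10 comes from linalool, C8 from the catalyst, and C6 and C7 are set in the ring closure under control of C8 alone.

Assumption: germacrane numbering (C1–C15) is used for every carbon that ends up in the target skeleton, OTMP means (2,2,6,6-tetramethylpiperidin-1-yl)oxy, and commercial (R)-(−)-linalool of at least 97% ee is the starting material.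

## Route

Step 1
Reactants: 1 (R)-(−)-linalool
Product: 2 (R)-3,7-dimethyl-3-(triethylsilyloxy)octa-1,6-diene
Conditions: TESOTf, 2,6-lutidine, CH2Cl2, −78 → 0 °C
Reagents that add atoms: triethylsilyl triflate, CC[Si](CC)(CC)OS(=O)(=O)C(F)(F)F
Why: Silyl ether formation on the tertiary alcohol; C10 (R) comes from the chiral pool and is blocked so that the later C7 aldehyde cannot lactolise onto it.

Step 2
Reactants: 2 (R)-3,7-dimethyl-3-(triethylsilyloxy)octa-1,6-diene
Product: 3 (R)-2-methyl-2-(triethylsilyloxy)pentanedial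
Conditions: O3, pyridine (3 equiv), CH2Cl2, −78 °C
Reagents that add atoms: ozone, [O-][O+]=O
Why: Pyridine-mediated reductive ozonolysis cleaves both alkenes directly to carbonyls; the C1 aldehyde has no α-hydrogen and the C7 aldehyde has two, which differentiates the two ends for steps 3 and 4.

Step 3
Reactants: 3 (R)-2-methyl-2-(triethylsilyloxy)pentanedial
Product: 4 (2R,4R)-2-methyl-4-[(2,2,6,6-tetramethylpiperidin-1-yl)oxy]-2-(triethylsilyloxy)pentanedial
Conditions: TEMPO (1.3 equiv), (5R)-5-benzyl-2,2,3-trimethylimidazolidin-4-one·TFA (20 mol %, first-generation MacMillan catalyst), CuCl2·2H2O (10 mol %), air, acetone, −10 °C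
Reagents that add atoms: TEMPO, CC1(C)CCCC(C)(C)N1[O]
Why: Enamine organocatalytic α-oxyamination with copper/TEMPO co-catalysis; only the C7 aldehyde can form an enamine, and the (5R)-benzyl group shields one enamine face so that oxygen is delivered to give 8R.

Step 4
Reactants: 4 (2R,4R)-2-methyl-4-OTMP-2-(triethylsilyloxy)pentanedial; 5 methyl acrylate
Product: 6 methyl (3RS,4R,6R)-3-hydroxy-6-methyl-2-methylidene-7-oxo-4-OTMP-6-(triethylsilyloxy)heptanoate
Conditions: 5 (5 equiv), DABCO (1 equiv), 1,4-dioxane/H2O 1:1, rt, 3–5 d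
Reagents that add atoms: none
Why: Morita–Baylis–Hillman reaction at the C7 aldehyde, which carries an activating α-oxygen and an α-hydrogen, while the α-quaternary C1 aldehyde is too hindered to react; the new C7 carbinol is a mixture that is erased in step 5.

Step 5
Reactants: 6 methyl (3RS,4R,6R)-3-hydroxy-6-methyl-2-methylidene-7-oxo-4-OTMP-6-(triethylsilyloxy)heptanoate
Product: 7 methyl (2Z,4R,6R)-2-(chloromethyl)-6-methyl-7-oxo-4-OTMP-6-(triethylsilyloxy)hept-2-enoate
Conditions: NCS, Me2S, CH2Cl2, −20 → 0 °C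
Reagents that add atoms: N-chlorosuccinimide, ClN1C(=O)CCC1=O
Why: Corey–Kim activation of the allylic alcohol and SN2′ return of chloride gives the thermodynamically preferred (Z)-2-(chloromethyl)enoate with C8 trans to the ester; the aldehyde, silyl ether and alkoxyamine are inert.

Step 6
Reactants: 7 methyl (2Z,4R,6R)-2-(chloromethyl)-6-methyl-7-oxo-4-OTMP-6-(triethylsilyloxy)hept-2-enoate; 8 (Z)-3-methylpent-2-en-4-yn-1-ol
Product: 11 methyl (2Z,4R,6R,7RS,10Z)-2-(chloromethyl)-6,10-dimethyl-4-OTMP-6,7,12-tris(triethylsilyloxy)dodeca-2,10-dien-8-ynoate, via dilithio enynol 9 (not isolated), via dilithium dialkoxide 10 (not isolated)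
Conditions: 8, n-BuLi (2.05 equiv), THF, −78 → 0 °C; 7, −78 °C; TESOTf (2.5 equiv), 2,6-lutidine, −78 → −40 °C
Reagents that add atoms: triethylsilyl triflate, CC[Si](CC)(CC)OS(=O)(=O)C(F)(F)F
Why: Acetylide 1,2-addition to the non-enolisable C1 aldehyde at −78 °C is faster than SN2′ attack on the allyl chloride or attack on the ester, and both lithium alkoxides are silylated in the flask; the C1 carbinol is an epimer mixture that is removed in step 10.

Step 7
Reactants: 11 methyl (2Z,4R,6R,7RS,10Z)-2-(chloromethyl)-6,10-dimethyl-4-OTMP-6,7,12-tris(triethylsilyloxy)dodeca-2,10-dien-8-ynoate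
Product: 13 methyl (2Z,4R,6R,7RS,10Z)-2-(chloromethyl)-6,10-dimethyl-12-oxo-4-OTMP-6,7-bis(triethylsilyloxy)dodeca-2,10-dien-8-ynoate, via alkoxysulfonium chloride 12 (not isolated)
Conditions: (COCl)2, DMSO, CH2Cl2, −78 → −40 °C; i-Pr2NEt, −78 → −20 °C
Reagents that add atoms: none
Why: Swern oxidation applied directly to a primary triethylsilyl ether; chlorodimethylsulfonium cleaves only the unhindered primary Si–O bond, the secondary and tertiary silyl ethers stay, and the hindered base at low temperature spares the allyl chloride and the (Z)-enal.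

Step 8
Reactants: 13 methyl (2Z,4R,6R,7RS,10Z)-2-(chloromethyl)-6,10-dimethyl-12-oxo-4-OTMP-6,7-bis(triethylsilyloxy)dodeca-2,10-dien-8-ynoate
Product: 15 (1RS,6S,7R,8R,10R)-8-OTMP-1,10-bis(triethylsilyloxy)germacra-4Z,11(13)-dien-2-yn-6,12-olide, via macrocyclic hydroxy ester 14 (not isolated)
Conditions: CrCl2 (10 equiv), NaI (0.2 equiv), DMF/THF 1:3, rt, 13 added over 12 h to 2 mM
Reagents that add atoms: none
Why: Intramolecular Nozaki–Hiyama–Kishi allylation in which the allylchromium attacks the C6 aldehyde through C7 (SE2′) in a chair transition state and the chromium alkoxide then closes the lactone onto C12; the usual anti preference of allylchromium reagents gives the 6,7-trans lactone, and with H8 eclipsing the alkene (A-1,3 strain) the aldehyde enters anti to the bulky C8 alkoxyamine, so C8 alone sets C6 (S) and C7.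

Step 9
Reactants: 15 (1RS,6S,7R,8R,10R)-8-OTMP-1,10-bis(triethylsilyloxy)germacra-4Z,11(13)-dien-2-yn-6,12-olide
Product: 16 (1RS,6S,7S,8R,10R)-1,8,10-trihydroxygermacra-4Z,11(13)-dien-2-yn-6,12-olide
Conditions: Zn dust, AcOH/THF/H2O 3:1:1, 40 °C
Reagents that add atoms: none
Why: Reductive N–O cleavage of the alkoxyamine and acid solvolysis of both silyl ethers in one operation; the unactivated enyne and the α-methylene lactone are not reduced by unactivated zinc in acetic acid.

Step 10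
Reactants: 16 (1RS,6S,7S,8R,10R)-1,8,10-trihydroxygermacra-4Z,11(13)-dien-2-yn-6,12-olide
Product: 18 (6S,7S,8R,10R)-8-hydroxy-1-oxo-3,10-epoxygermacra-2,4Z,11(13)-trien-6,12-olide, via hydroxy ynone 17 (not isolated)
Conditions: MnO2, CH2Cl2, rt; filter; Ph3PAuNTf2 (5 mol %), CH2Cl2, rt
Reagents that add atoms: none
Why: MnO2 oxidises only the propargylic C1 carbinol, and the resulting α′-hydroxy ynone undergoes gold-catalysed 5-endo-dig oxa-Michael cycloisomerisation of O10 onto C3 to give the 3(2H)-furanone with release of alkyne strain; the C8 hydroxyl could only form a seven-membered ring, and C10 is untouched.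

Step 11
Reactants: 19 tert-butyl acrylate; 20 acetaldehyde
Product: 21 tert-butyl 3-hydroxy-2-methylidenebutanoate
Conditions: DABCO (0.3 equiv), 1,4-dioxane/H2O 1:1, rt, 5 d
Reagents that add atoms: none
Why: Morita–Baylis–Hillman reaction; the racemic carbinol is erased in step 12.

Step 12
Reactants: 21 tert-butyl 3-hydroxy-2-methylidenebutanoate
Product: 23 tert-butyl (E)-2-(acetoxymethyl)but-2-enoate, via secondary acetate 22 (not isolated)
Conditions: Ac2O, Et3N, DMAP (cat.), CH2Cl2, 0 °C; then DABCO (0.3 equiv), THF, 60 °C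
Reagents that add atoms: acetic anhydride, CC(=O)OC(C)=O
Why: Acetylation followed by amine-catalysed SN2′–SN2′ allylic transposition to the conjugated primary acetate, which for acrylate esters is the (E) isomer with methyl trans to the carboxyl.

Step 13
Reactants: 23 tert-butyl (E)-2-(acetoxymethyl)but-2-enoate
Product: 24 (E)-2-(acetoxymethyl)but-2-enoic acid
Conditions: TFA/CH2Cl2 1:4, 0 °C → rt
Reagents that add atoms: none
Why: Acidolysis of the tert-butyl ester by loss of isobutene; the acetate and the alkene geometry are unaffected.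

Step 14
Reactants: 18 (6S,7S,8R,10R)-8-hydroxy-1-oxo-3,10-epoxygermacra-2,4Z,11(13)-trien-6,12-olide; 24 (E)-2-(acetoxymethyl)but-2-enoic acid
Product: 26 (6S,7S,8R,10R)-8-[(E)-2-(acetoxymethyl)but-2-enoyloxy]-1-oxo-3,10-epoxygermacra-2,4Z,11(13)-trien-6,12-olide (target CNP0176571.1), via mixed anhydride 25 (not isolated)
Conditions: 24, 2,4,6-trichlorobenzoyl chloride, Et3N, THF, rt; then 18, DMAP, toluene, rt
Reagents that add atoms: none
Why: Yamaguchi esterification of the only free hydroxyl; the β-methyl group of the acid slows conjugate addition of DMAP, and no stereocentre is touched.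

## Compound list

1 | (R)-(−)-linalool | C=C[C@](C)(O)CCC=C(C)C | starting material
2 | (R)-3,7-dimethyl-3-(triethylsilyloxy)octa-1,6-diene | C=C[C@](C)(O[Si](CC)(CC)CC)CCC=C(C)C | intermediate
3 | (R)-2-methyl-2-(triethylsilyloxy)pentanedial | O=C[C@](C)(O[Si](CC)(CC)CC)CCC=O | intermediate
4 | (2R,4R)-2-methyl-4-OTMP-2-(triethylsilyloxy)pentanedial | O=C[C@](C)(O[Si](CC)(CC)CC)C[C@@H](ON1C(C)(C)CCCC1(C)C)C=O | intermediate
5 | methyl acrylate | C=CC(=O)OC | starting material
6 | methyl (3RS,4R,6R)-3-hydroxy-6-methyl-2-methylidene-7-oxo-4-OTMP-6-(triethylsilyloxy)heptanoate | O=C[C@](C)(O[Si](CC)(CC)CC)C[C@@H](ON1C(C)(C)CCCC1(C)C)C(O)C(=C)C(=O)OC | intermediate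
7 | methyl (2Z,4R,6R)-2-(chloromethyl)-6-methyl-7-oxo-4-OTMP-6-(triethylsilyloxy)hept-2-enoate | O=C[C@](C)(O[Si](CC)(CC)CC)C[C@@H](ON1C(C)(C)CCCC1(C)C)/C=C(\CCl)C(=O)OC | intermediate
8 | (Z)-3-methylpent-2-en-4-yn-1-ol | C#C/C(C)=C\CO | starting material
9 | dilithio derivative of 8 (lithium alkoxide and lithium acetylide) | [Li+].[Li+].[C-]#C/C(C)=C\C[O-] | intermediate (not isolated)
10 | dilithium C1,C6-dialkoxide of the acetylide adduct | [Li+].[Li+].[O-]C/C=C(/C)C#CC([O-])[C@](C)(O[Si](CC)(CC)CC)C[C@@H](ON1C(C)(C)CCCC1(C)C)/C=C(\CCl)C(=O)OC | intermediate (not isolated)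
11 | methyl (2Z,4R,6R,7RS,10Z)-2-(chloromethyl)-6,10-dimethyl-4-OTMP-6,7,12-tris(triethylsilyloxy)dodeca-2,10-dien-8-ynoate | CC[Si](CC)(CC)OC/C=C(/C)C#CC(O[Si](CC)(CC)CC)[C@](C)(O[Si](CC)(CC)CC)C[C@@H](ON1C(C)(C)CCCC1(C)C)/C=C(\CCl)C(=O)OC | intermediate
12 | C6 alkoxydimethylsulfonium chloride of 11 (primary silyl group lost) | C[S+](C)OC/C=C(/C)C#CC(O[Si](CC)(CC)CC)[C@](C)(O[Si](CC)(CC)CC)C[C@@H](ON1C(C)(C)CCCC1(C)C)/C=C(\CCl)C(=O)OC.[Cl-] | intermediate (not isolated)
13 | methyl (2Z,4R,6R,7RS,10Z)-2-(chloromethyl)-6,10-dimethyl-12-oxo-4-OTMP-6,7-bis(triethylsilyloxy)dodeca-2,10-dien-8-ynoate | O=C/C=C(/C)C#CC(O[Si](CC)(CC)CC)[C@](C)(O[Si](CC)(CC)CC)C[C@@H](ON1C(C)(C)CCCC1(C)C)/C=C(\CCl)C(=O)OC | intermediate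
14 | methyl (1RS,6S,7R,8R,10R)-6-hydroxy-8-OTMP-1,10-bis(triethylsilyloxy)germacra-4Z,11(13)-dien-2-yn-12-oate (formed as its chromium alkoxide) | C=C(C(=O)OC)[C@@H]1[C@@H](O)/C=C(/C)C#CC(O[Si](CC)(CC)CC)[C@](C)(O[Si](CC)(CC)CC)C[C@H]1ON2C(C)(C)CCCC2(C)C | intermediate (not isolated)
15 | (1RS,6S,7R,8R,10R)-8-OTMP-1,10-bis(triethylsilyloxy)germacra-4Z,11(13)-dien-2-yn-6,12-olide | C=C1C(=O)O[C@H]2/C=C(/C)C#CC(O[Si](CC)(CC)CC)[C@](C)(O[Si](CC)(CC)CC)C[C@@H](ON3C(C)(C)CCCC3(C)C)[C@H]12 | intermediate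
16 | (1RS,6S,7S,8R,10R)-1,8,10-trihydroxygermacra-4Z,11(13)-dien-2-yn-6,12-olide | C=C1C(=O)O[C@H]2/C=C(/C)C#CC(O)[C@](C)(O)C[C@@H](O)[C@H]12 | intermediate
17 | (6S,7S,8R,10R)-8,10-dihydroxy-1-oxogermacra-4Z,11(13)-dien-2-yn-6,12-olide | C=C1C(=O)O[C@H]2/C=C(/C)C#CC(=O)[C@](C)(O)C[C@@H](O)[C@H]12 | intermediate (not isolated)
18 | (6S,7S,8R,10R)-8-hydroxy-1-oxo-3,10-epoxygermacra-2,4Z,11(13)-trien-6,12-olide | C=C1C(=O)O[C@H]2/C=C(/C)C3=CC(=O)[C@@](C)(C[C@@H](O)[C@H]12)O3 | intermediate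
19 | tert-butyl acrylate | C=CC(=O)OC(C)(C)C | starting material
20 | acetaldehyde | CC=O | starting material
21 | tert-butyl 3-hydroxy-2-methylidenebutanoate (racemic) | CC(O)C(=C)C(=O)OC(C)(C)C | intermediate
22 | tert-butyl 3-acetoxy-2-methylidenebutanoate (racemic) | CC(OC(C)=O)C(=C)C(=O)OC(C)(C)C | intermediate (not isolated)
23 | tert-butyl (E)-2-(acetoxymethyl)but-2-enoate | C/C=C(\COC(C)=O)C(=O)OC(C)(C)C | intermediate
24 | (E)-2-(acetoxymethyl)but-2-enoic acid | C/C=C(\COC(C)=O)C(=O)O | intermediate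
25 | (E)-2-(acetoxymethyl)but-2-enoic 2,4,6-trichlorobenzoic anhydride | C/C=C(\COC(C)=O)C(=O)OC(=O)c1c(Cl)cc(Cl)cc1Cl | intermediate (not isolated)
26 | (6S,7S,8R,10R)-8-[(E)-2-(acetoxymethyl)but-2-enoyloxy]-1-oxo-3,10-epoxygermacra-2,4Z,11(13)-trien-6,12-olide | C=C1C(=O)O[C@H]2/C=C(/C)C3=CC(=O)[C@@](C)(C[C@@H](OC(=O)/C(=C/C)COC(C)=O)[C@H]12)O3 | target

## Step count, longest linear sequence and main risks

Total step count: 14. Longest linear sequence: 11 (steps 1–10 and 14, from linalool).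

**Step 8 (ring closure)** is the most likely to fail. The ten-membered enyne ring is strained, two C1 epimers must both cyclise, and the C6/C7 configuration rests on C8 alone in a flexible chain. The fallback sets out from 11 and returns at 18, and it builds the furanone before the carbocycle. HF·pyridine removes the three silyl groups to give the triol allyl chloride F1. MnO2 oxidises the allylic and the propargylic carbinol to the keto aldehyde F2, and Ph3PAuNTf2 closes this to the furanone enal F3. CrCl2/NaI then closes the ring on this rigid precursor through the macrocyclic hydroxy ester F4 to the furanone lactone F5. Zn/AcOH cleaves the N–O bond of F5 to give 18.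

**Step 4 (Morita–Baylis–Hillman)** may be slow on the hindered α-aminoxy aldehyde, may touch the C1 aldehyde, or may epimerise C8 under DABCO. The fallback sets out from 2 and returns at 7, and it unmasks the two aldehydes one after the other and replaces the amine-catalysed step by a vinylmetal addition. One equivalent of ozone (Sudan Red 7B end point) cleaves only the trisubstituted alkene of 2 to give the vinyl aldehyde F6. The α-oxyamination of step 3 gives the aminoxy aldehyde F7. The preformed vinylalane F8 (from methyl propiolate, i-Bu2AlH and N-methylmorpholine N-oxide) adds at −78 °C to give the allylic alcohol F9. Corey–Kim chlorination gives the allyl chloride F10. Ozonolysis of the remaining vinyl group, which spares the electron-poor enoate, gives 7.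

**Step 6 (acetylide addition)** may suffer SN2′ attack of the acetylide or an alkoxide on the 2-(chloromethyl)enoate. The fallback sets out from 6 and 8 and returns at 11, and it forms the C1–C2 bond before any allylic halide is present. Compound 8 is silylated (TESCl, imidazole) to the enynyl silyl ether F11 and lithiated to the lithium acetylide F12. F12 is added in excess to 6, whose free hydroxyl consumes one equivalent, to give the diol F13. Corey–Kim chlorination converts only the allylic hydroxyl, since the neopentyl propargylic carbinol is returned unchanged, and gives the chloro alcohol F14. TESOTf/2,6-lutidine then gives 11.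

## Further compounds

F1 | step 8 | methyl (2Z,4R,6R,7RS,10Z)-2-(chloromethyl)-6,7,12-trihydroxy-6,10-dimethyl-4-OTMP-dodeca-2,10-dien-8-ynoate | OC/C=C(/C)C#CC(O)[C@](C)(O)C[C@@H](ON1C(C)(C)CCCC1(C)C)/C=C(\CCl)C(=O)OC
F2 | step 8 | methyl (2Z,4R,6R,10Z)-2-(chloromethyl)-6-hydroxy-6,10-dimethyl-7,12-dioxo-4-OTMP-dodeca-2,10-dien-8-ynoate | O=C/C=C(/C)C#CC(=O)[C@](C)(O)C[C@@H](ON1C(C)(C)CCCC1(C)C)/C=C(\CCl)C(=O)OC
F3 | step 8 | methyl (2Z,4R)-2-(chloromethyl)-5-[(2R)-2-methyl-3-oxo-5-[(Z)-4-oxobut-2-en-2-yl]-2,3-dihydrofuran-2-yl]-4-OTMP-pent-2-enoate | O=C/C=C(/C)C1=CC(=O)[C@@](C)(C[C@@H](ON2C(C)(C)CCCC2(C)C)/C=C(\CCl)C(=O)OC)O1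
F4 | step 8 | methyl (6S,7R,8R,10R)-6-hydroxy-1-oxo-8-OTMP-3,10-epoxygermacra-2,4Z,11(13)-trien-12-oate (not isolated) | C=C(C(=O)OC)[C@@H]1[C@@H](O)/C=C(/C)C2=CC(=O)[C@@](C)(C[C@H]1ON3C(C)(C)CCCC3(C)C)O2
F5 | step 8 | (6S,7R,8R,10R)-1-oxo-8-OTMP-3,10-epoxygermacra-2,4Z,11(13)-trien-6,12-olide | C=C1C(=O)O[C@H]2/C=C(/C)C3=CC(=O)[C@@](C)(C[C@@H](ON4C(C)(C)CCCC4(C)C)[C@H]12)O3
F6 | step 4 | (R)-4-methyl-4-(triethylsilyloxy)hex-5-enal | C=C[C@](C)(O[Si](CC)(CC)CC)CCC=O
F7 | step 4 | (2R,4R)-4-methyl-2-OTMP-4-(triethylsilyloxy)hex-5-enal | C=C[C@](C)(O[Si](CC)(CC)CC)C[C@@H](ON1C(C)(C)CCCC1(C)C)C=O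
F8 | step 4 | methyl 2-(diisobutylalumanyl)prop-2-enoate | C=C([Al](CC(C)C)CC(C)C)C(=O)OC
F9 | step 4 | methyl (3RS,4R,6R)-3-hydroxy-6-methyl-2-methylidene-4-OTMP-6-(triethylsilyloxy)oct-7-enoate | C=C[C@](C)(O[Si](CC)(CC)CC)C[C@@H](ON1C(C)(C)CCCC1(C)C)C(O)C(=C)C(=O)OC
F10 | step 4 | methyl (2Z,4R,6R)-2-(chloromethyl)-6-methyl-4-OTMP-6-(triethylsilyloxy)octa-2,7-dienoate | C=C[C@](C)(O[Si](CC)(CC)CC)C[C@@H](ON1C(C)(C)CCCC1(C)C)/C=C(\CCl)C(=O)OC
F11 | step 6 | (Z)-triethyl[(3-methylpent-2-en-4-yn-1-yl)oxy]silane | C#C/C(C)=C\CO[Si](CC)(CC)CC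
F12 | step 6 | lithium acetylide of F11 | [Li+].[C-]#C/C(C)=C\CO[Si](CC)(CC)CC
F13 | step 6 | methyl (3RS,4R,6R,7RS,10Z)-3,7-dihydroxy-6,10-dimethyl-2-methylidene-4-OTMP-6,12-bis(triethylsilyloxy)dodec-10-en-8-ynoate | CC[Si](CC)(CC)OC/C=C(/C)C#CC(O)[C@](C)(O[Si](CC)(CC)CC)C[C@@H](ON1C(C)(C)CCCC1(C)C)C(O)C(=C)C(=O)OC
F14 | step 6 | methyl (2Z,4R,6R,7RS,10Z)-2-(chloromethyl)-7-hydroxy-6,10-dimethyl-4-OTMP-6,12-bis(triethylsilyloxy)dodeca-2,10-dien-8-ynoate | CC[Si](CC)(CC)OC/C=C(/C)C#CC(O)[C@](C)(O[Si](CC)(CC)CC)C[C@@H](ON1C(C)(C)CCCC1(C)C)/C=C(\CCl)C(=O)OC
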